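**Retrosynthetic overview**
1. The pyran ring of the ketal is closed last: acid-mediated ketalisation of the methyl lactol obtained by MeLi addition to a γ-lactone that hangs on C11 of lasiodiplodin.
2. The ArCH2–C bond comes from Michael addition of the enolate of (S)-4-methyloxolan-2-one to the ortho-quinone methide of a lasiodiplodin Mannich base.
3. The oxolane ring and its methyl stereocentre come from a catalytic desymmetrising Baeyer–Villiger ring expansion (1,2-alkyl shift to oxygen, 4→5) of 3-methylcyclobutanone; that centre then controls the other two ketal centres.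
4. Lasiodiplodin comes from late C–H borylation/oxidation of its 12-deoxy macrolide, which comes from Mitsunobu macrolactonisation of the B-alkyl Suzuki product of 2-bromo-6-methoxybenzoic acid and (S)-non-8-en-2-ol.
5. Ring order: oxolane (as lactone, separate branch), then the 12-membered lactone, then the pyran ketal; the benzene ring is bought.

Assumption: 3-bromophenol, 6-bromohex-1-ene, (S)-methyloxirane and 3-methylcyclobutanone are bought; locants C3 and C10a–C14 follow 2-benzoxacyclododecin (lasiodiplodin) numbering.

**Step 1**
Reactants: 1 3-bromophenol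
Product: 2 1-bromo-3-methoxybenzene
Conditions: MeI, K2CO3, acetone, reflux
Reagents that add atoms: iodomethane CI
Why: Williamson O-methylation of the phenoxide (SN2), no stereocentre involved.

**Step 2**
Reactants: 2 1-bromo-3-methoxybenzene
Product: 4 2-bromo-6-methoxybenzoic acid, via aryllithium 3 (not isolated)
Conditions: LDA, THF, −78 °C; CO2 (g), −78 °C → rt; 1 M HCl
Reagents that add atoms: carbon dioxide O=C=O
Why: Directed ortho-lithiation removes the most acidic C–H, the one flanked by OMe and Br (−78 °C prevents aryne formation), and carboxylation of the aryllithium gives the acid.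

**Step 3**
Reactants: 5 6-bromohex-1-ene; 6 (S)-2-methyloxirane
Product: 8 (S)-non-8-en-2-ol, via Grignard reagent 7 (not isolated)
Conditions: Mg, THF; then 6, CuI (10 mol %), THF, −30 → 0 °C; 1 M HCl
Reagents that add atoms: none
Why: Copper-catalysed Grignard opening of the epoxide at its unsubstituted carbon (SN2) leaves the (S) centre of 6 untouched.

**Step 4**
Reactants: 8 (S)-non-8-en-2-ol; 4 2-bromo-6-methoxybenzoic acid
Product: 10 2-[(8S)-8-hydroxynonyl]-6-methoxybenzoic acid, via alkylborane 9 (not isolated)
Conditions: 9-BBN (2.2 equiv), THF, 0 °C → rt; then 4, Pd(dppf)Cl2 (5 mol %), 3 M aq K3PO4, DMF, 60 °C; 1 M HCl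
Reagents that add atoms: none
Why: Anti-Markovnikov hydroboration followed by B-alkyl Suzuki–Miyaura coupling, with the alcohol masked in situ as its borinate and the acid as its carboxylate; the stereocentre is not touched.

**Step 5**
Reactants: 10 2-[(8S)-8-hydroxynonyl]-6-methoxybenzoic acid
Product: 11 (3R)-14-methoxy-3-methyl-3,4,5,6,7,8,9,10-octahydro-1H-2-benzoxacyclododecin-1-one (12-deoxylasiodiplodin)
Conditions: PPh3, DIAD, toluene (0.005 M, slow addition), rt
Reagents that add atoms: none
Why: Mitsunobu macrolactonisation, in which the hindered carboxylate acts as nucleophile and displaces the activated secondary alcohol by SN2, inverting (S) to the required (R).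

**Step 6**
Reactants: 11 12-deoxylasiodiplodin
Product: 13 (R)-lasiodiplodin, via arylboronate 12 (not isolated)
Conditions: [Ir(OMe)(cod)]2 (1.5 mol %), dtbpy (3 mol %), B2pin2 (1.0 equiv), THF, 80 °C; then Oxone, acetone/H2O, rt
Reagents that add atoms: Oxone (potassium peroxymonosulfate) [K+].OOS([O-])(=O)=O
Why: Sterically controlled iridium-catalysed C–H borylation takes the only arene C–H without an ortho substituent (C12), and oxidation of the C–B bond gives the phenol.

**Step 7**
Reactants: 13 (R)-lasiodiplodin
Product: 14 11-[(dimethylamino)methyl]lasiodiplodin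
Conditions: 37% aq CH2O, 40% aq Me2NH, EtOH, 25 → 50 °C
Reagents that add atoms: formaldehyde C=O; dimethylamine CNC
Why: Phenol Mannich reaction (ortho-aminomethylation through the hydrogen-bonded iminium ion) is expected to favour C11, which is ortho to OH and para to OMe, over C13, which sits between two oxygen substituents.

**Step 8**
Reactants: 15 3-methylcyclobutan-1-one
Product: 17 (S)-4-methyloxolan-2-one, via Criegee adduct 16 (not isolated)
Conditions: confined chiral imidodiphosphorimidate (IDPi) Brønsted acid (2 mol %), 30% aq H2O2 (1.5 equiv), CHCl3, −40 °C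
Reagents that add atoms: hydrogen peroxide OO
Why: Proposed new method: a confined, strongly acidic chiral IDPi acid as catalyst for the desymmetrising Baeyer–Villiger oxidation of a small 3-alkylcyclobutanone; the acid hydrogen-bonds ketone and H2O2, Criegee adduct 16 forms inside the pocket, and the pocket wall holds the puckered ring so that only one of the two enantiotopic CH2 groups is antiperiplanar to the O–O bond and undergoes the 1,2-shift to oxygen (ring expansion 4→5), which sets the (S) methyl-bearing centre (the catalyst antipode that gives (S)-17 is chosen by rotation against the known lactone); the closest known reaction type is the chiral BINOL-phosphoric-acid-catalysed Baeyer–Villiger oxidation of 3-arylcyclobutanones with H2O2, whose open pocket is expected to discriminate a methyl group poorly.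

**Step 9**
Reactants: 14 11-[(dimethylamino)methyl]lasiodiplodin; 17 (S)-4-methyloxolan-2-one
Product: 21 11-{[(3S,4S)-4-methyl-2-oxooxolan-3-yl]methyl}lasiodiplodin, via ammonium iodide 18 (not isolated), via lithium enolate 19 (not isolated), via quinone methide 20 (not isolated)
Conditions: 14, MeI (1.05 equiv), MeCN, rt, evaporate; separately 17 (1.5 equiv), LiHMDS (2.7 equiv), THF, −78 °C; add 18 in THF/DMPU, −78 → −20 °C; AcOH
Reagents that add atoms: none
Why: Quaternisation and base-induced 1,4-elimination of trimethylamine give the ortho-quinone methide, which takes up the lactone lithium enolate by Michael addition; the enolate reacts on the face anti to the neighbouring 4-methyl group, so the new centre is set trans (3S,4S).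

**Step 10**
Reactants: 21 11-{[(3S,4S)-4-methyl-2-oxooxolan-3-yl]methyl}lasiodiplodin
Product: 23 lasiodiplactone A, via methyl lactol 22 (not isolated)
Conditions: MeLi (2.3 equiv), THF, −78 °C; AcOH; then PPTS (10 mol %), CH2Cl2, 4 Å MS, rt
Reagents that add atoms: methyllithium [Li]C
Why: 1,2-Addition of MeLi to the γ-lactone stops at the lithium lactolate at −78 °C (the di-ortho-substituted macrolactone is inert), and acid-catalysed intramolecular ketalisation through the oxocarbenium ion can only give the cis-fused ketal, so the ketal carbon is set (S) by the adjacent centre.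

**Compound list**
1 | 3-bromophenol | Oc1cccc(Br)c1 | starting material
2 | 1-bromo-3-methoxybenzene | COc1cccc(Br)c1 | intermediate
3 | (2-bromo-6-methoxyphenyl)lithium | COc1cccc(Br)c1[Li] | intermediate
4 | 2-bromo-6-methoxybenzoic acid | COc1cccc(Br)c1C(=O)O | intermediate
5 | 6-bromohex-1-ene | C=CCCCCBr | starting material
6 | (S)-2-methyloxirane | C[C@H]1CO1 | starting material
7 | hex-5-en-1-ylmagnesium bromide | C=CCCCC[Mg]Br | intermediate
8 | (S)-non-8-en-2-ol | C[C@H](O)CCCCCC=C | intermediate
9 | 9-{(8S)-8-[(9-borabicyclo[3.3.1]nonan-9-yl)oxy]nonyl}-9-borabicyclo[3.3.1]nonane | C[C@H](OB1C2CCCC1CCC2)CCCCCCCB1C2CCCC1CCC2 | intermediate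
10 | 2-[(8S)-8-hydroxynonyl]-6-methoxybenzoic acid | COc1cccc(CCCCCCC[C@H](C)O)c1C(=O)O | intermediate
11 | (3R)-14-methoxy-3-methyl-3,4,5,6,7,8,9,10-octahydro-1H-2-benzoxacyclododecin-1-one (12-deoxylasiodiplodin) | COc1cccc2c1C(=O)O[C@H](C)CCCCCCC2 | intermediate
12 | 12-(4,4,5,5-tetramethyl-1,3,2-dioxaborolan-2-yl)-12-deoxylasiodiplodin | COc1cc(B3OC(C)(C)C(C)(C)O3)cc2c1C(=O)O[C@H](C)CCCCCCC2 | intermediate
13 | (R)-lasiodiplodin, (3R)-12-hydroxy-14-methoxy-3-methyl-3,4,5,6,7,8,9,10-octahydro-1H-2-benzoxacyclododecin-1-one | COc1cc(O)cc2c1C(=O)O[C@H](C)CCCCCCC2 | intermediate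
14 | 11-[(dimethylamino)methyl]lasiodiplodin | COc1cc(O)c(CN(C)C)c2c1C(=O)O[C@H](C)CCCCCCC2 | intermediate
15 | 3-methylcyclobutan-1-one | CC1CC(=O)C1 | starting material
16 | 1-hydroperoxy-3-methylcyclobutan-1-ol | CC1CC(O)(OO)C1 | intermediate
17 | (S)-4-methyloxolan-2-one | C[C@H]1CC(=O)OC1 | intermediate
18 | 11-[(trimethylammonio)methyl]lasiodiplodin iodide | COc1cc(O)c(C[N+](C)(C)C)c2c1C(=O)O[C@H](C)CCCCCCC2.[I-] | intermediate
19 | lithium (S)-3-methyl-2,3-dihydrofuran-5-olate (enolate of 17) | C[C@@H]1COC(O[Li])=C1 | intermediate
20 | lasiodiplodin ortho-quinone methide (11-methylidene, 12-oxo) | COC1=CC(=O)C(=C)C2=C1C(=O)O[C@H](C)CCCCCCC2 | intermediate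
21 | 11-{[(3S,4S)-4-methyl-2-oxooxolan-3-yl]methyl}lasiodiplodin | COc1cc(O)c(C[C@H]3[C@H](C)COC3=O)c2c1C(=O)O[C@H](C)CCCCCCC2 | intermediate
22 | 11-{[(3S,4S)-2-hydroxy-2,4-dimethyloxolan-3-yl]methyl}lasiodiplodin (anomer mixture) | COc1cc(O)c(C[C@H]3[C@H](C)COC3(C)O)c2c1C(=O)O[C@H](C)CCCCCCC2 | intermediate
23 | lasiodiplactone A | COc1cc2c(c3c1C(=O)O[C@H](C)CCCCCCC3)C[C@H]1[C@H](C)CO[C@@]1(C)O2 | target

**Step count**
Total: 10 steps. Longest linear sequence: 8 steps (1, 2, 4, 5, 6, 7, 9, 10).

**Three steps most likely to fail, with fallbacks**

Step 7 (Mannich reaction). The risk is regioselectivity (C11 against C13) and double aminomethylation; the C11 preference rests on analogy with simpler 3-methoxyphenols, not on data for lasiodiplodin. The fallback sets out from 13 and comes back at 14. Compound 13 is ortho-formylated through its magnesium phenoxide (MgCl2, Et3N, paraformaldehyde, MeCN, reflux), a chelate-controlled reaction that gives the salicylaldehyde 11-formyllasiodiplodin F1. F1 is easy to separate from any C13 isomer and to assign by NOE. Reductive amination of F1 with dimethylamine and NaBH(OAc)3 then gives 14.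

Step 8 (the proposed catalytic Baeyer–Villiger ring expansion). The risk is low enantioselectivity, because the catalyst must tell a methyl group from hydrogen. The fallback uses known chemistry, does not start from a route compound, and comes back at 17. Commercial 4-methylfuran-2(5H)-one F2 replaces 15 and is hydrogenated with a Ru(II)–BINAP catalyst under H2 pressure, a known asymmetric hydrogenation of β-substituted butenolides; the BINAP antipode that gives (S)-17 is used.

Step 9 (quinone methide plus lactone enolate). The risks are oligomerisation of 20, self-condensation of the enolate and double alkylation. The fallback sets out from 17 and from 14 (through 18) and comes back at 23, so step 10 is no longer needed. Lactone 17 is treated with MeLi at −78 °C to give the lactol (4S)-2,4-dimethyloxolan-2-ol F3. Acid-catalysed dehydration of F3 (cat. TsOH, distillation) gives the enol ether (S)-3,5-dimethyl-2,3-dihydrofuran F4. Heating 18 with excess F4 and K2CO3 in MeCN (60 °C) releases 20, which adds F4 in the known inverse-demand hetero-Diels–Alder manner used for related furo[2,3-b]chroman ketals. Addition occurs anti to the ring methyl group and gives 23 directly.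

**Further compounds**
F1 | step 7 | 11-formyllasiodiplodin | COc1cc(O)c(C=O)c2c1C(=O)O[C@H](C)CCCCCCC2
F2 | step 8 | 4-methylfuran-2(5H)-one | CC1=CC(=O)OC1
F3 | step 9 | (4S)-2,4-dimethyloxolan-2-ol | C[C@H]1CC(C)(O)OC1
F4 | step 9 | (S)-3,5-dimethyl-2,3-dihydrofuran | CC1=C[C@H](C)CO1
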